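**Retrosynthetic overview**

1. Numbering used in the text: heavy atoms in the order of the target SMILES (O = 10; methyls C1, C7, C12, C16, C20, C21); ring A = C3–C6/C8, ring B = eight-membered, ring C = C11/C13/C14/C15/C23/C24, ring D = C15/C17–C19/C22/C23.
2. 42 ⇐ hydroboration of the ring B diene (C8=C9, C2=C3) ⇐ dehydration ⇐ McMurry closure of ring B at C2=C3 ⇐ asymmetric conjugate addition/aldol that attaches ring A (cyclopentenone + methyl) to a C9 aldehyde.
3. C9 aldehyde and C2 methyl ketone ⇐ ozonolysis of a propenyl group and acetonylation of C25 on a trans-decalin (rings C, D) ⇐ Wolff–Kishner removal of a temporary C22 ketone ⇐ key 6-endo radical cyclization C14→C15 that closes ring C.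
4. Enabling feature: C15 is the methyl-bearing quaternary atom shared by rings C and D and lies 1,3 to C22, the ring D methylene next to the gem-dimethyl carbon C19. A ketone parked on C22 makes C23=C15 an enone with C15 as β-carbon, while its α-carbon C23 already carries the tether C24–C11–C13–C14 ending in a primary CH2.
5. Cyclization precursor ⇐ Ireland–Claisen rearrangement (C11–C24 bond, quaternary C11) of an (S)-allylic ester of (ring D)acetic acid; ring order: D (from 3-methylcyclohexenone), C (step 9), A (from cyclopentenone), B (step 17).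

Key step: step 9

Remarks: all compounds are single enantiomers unless noted. C8 and C9 are deliberately left uncorrected between steps 15 and 18 and are set only in steps 19–20. The conjugate-addition ligand enantiomer is assumed to be the one that gives the (S)-3-methyl enolate.

**Route**

Step 1
Reactants: 1 tert-butyl(but-3-yn-1-yloxy)dimethylsilane
Product: 3 (E)-tert-butyl[(4-iodo-3-methylbut-3-en-1-yl)oxy]dimethylsilane, via alkenylalane 2 (not isolated)
Conditions: Me3Al (2.5 equiv), Cp2ZrCl2 (0.25 equiv), CH2Cl2, 0 °C to rt; then I2, THF, −30 °C to 0 °C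
Reagents that add atoms: trimethylaluminium (C[Al](C)C); iodine ([I][I])
Why: Negishi zirconium-catalysed syn-carboalumination puts methyl on the internal and aluminium on the terminal alkyne carbon, and iodinolysis with retention should give the pure (E)-trisubstituted vinyl iodide.

Step 2
Reactants: 3 (E)-tert-butyl[(4-iodo-3-methylbut-3-en-1-yl)oxy]dimethylsilane; 4 N-methoxy-N-methylacetamide
Product: 6 (E)-6-[(tert-butyldimethylsilyl)oxy]-4-methylhex-3-en-2-one, via vinyllithium 5 (not isolated)
Conditions: t-BuLi (2.1 equiv), Et2O, −78 °C; then 4, −78 °C to 0 °C; aq. NH4Cl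
Reagents that add atoms: none
Why: Lithium–iodine exchange keeps the alkene geometry and Weinreb-amide acylation stops at the ketone because the tetrahedral intermediate is a stable chelate.

Step 3
Reactants: 6 (E)-6-[(tert-butyldimethylsilyl)oxy]-4-methylhex-3-en-2-one
Product: 7 (2S,3E)-6-[(tert-butyldimethylsilyl)oxy]-4-methylhex-3-en-2-ol
Conditions: (R)-2-methyl-CBS-oxazaborolidine (0.2 equiv), BH3·SMe2 (0.7 equiv), THF, −30 °C; MeOH quench
Reagents that add atoms: none
Why: Corey–Bakshi–Shibata reduction with the alkenyl group as the large substituent, so the (R)-catalyst should deliver hydride to give the (S)-carbinol whose chirality is transferred in step 7.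

Step 4
Reactants: 7 (2S,3E)-6-[(tert-butyldimethylsilyl)oxy]-4-methylhex-3-en-2-ol; 8 bromoacetyl bromide
Product: 9 (2S,3E)-6-[(tert-butyldimethylsilyl)oxy]-4-methylhex-3-en-2-yl bromoacetate
Conditions: pyridine, CH2Cl2, 0 °C
Reagents that add atoms: none
Why: O-acylation of the secondary allylic alcohol by the acid bromide, which does not touch the carbinol stereocentre.

Step 5
Reactants: 10 3-methylcyclohex-2-en-1-one
Product: 14 3,6,6-trimethylcyclohex-2-en-1-one, via lithium enolate 11 (not isolated), via monomethylated enone 12 (not isolated), via lithium enolate 13 (not isolated)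
Conditions: LiN(iPr)2 (1.1 equiv), THF, −78 °C; MeI; then LiN(iPr)2 (1.1 equiv), −78 °C; MeI, −78 °C to rt
Reagents that add atoms: iodomethane (IC)
Why: Kinetic deprotonation of a cyclohexenone takes place at the α′ carbon, so two enolate methylations build the gem-dimethyl carbon (C19) next to the carbonyl (C22).

Step 6
Reactants: 14 3,6,6-trimethylcyclohex-2-en-1-one; 9 (2S,3E)-6-[(tert-butyldimethylsilyl)oxy]-4-methylhex-3-en-2-yl bromoacetate
Product: 17 (2S,3E)-6-[(tert-butyldimethylsilyl)oxy]-4-methylhex-3-en-2-yl (2,5,5-trimethyl-6-oxocyclohex-1-en-1-yl)acetate, via potassium dienolate 15 (not isolated), via deconjugated keto ester 16 (not isolated)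
Conditions: KN(SiMe3)2 (1.05 equiv), THF, −78 °C to −40 °C; 9, −78 °C to 0 °C; then DBU (0.2 equiv), CH2Cl2, rt
Reagents that add atoms: none
Why: With the α′ position blocked the base removes a γ-hydrogen, the extended dienolate is alkylated at its α-carbon (C23) by the reactive α-bromo ester (dienolate α-alkylation), and DBU moves the double bond back into conjugation.

Step 7
Reactants: 17 (2S,3E)-6-[(tert-butyldimethylsilyl)oxy]-4-methylhex-3-en-2-yl (2,5,5-trimethyl-6-oxocyclohex-1-en-1-yl)acetate
Product: 21 methyl (2R,3R,4E)-3-{2-[(tert-butyldimethylsilyl)oxy]ethyl}-3-methyl-2-(2,5,5-trimethyl-6-oxocyclohex-1-en-1-yl)hex-4-enoate, via silyl ketene acetal 18 (not isolated), via trimethylsilyl ester 19 (not isolated), via carboxylic acid 20 (not isolated)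
Conditions: LiN(iPr)2 (1.1 equiv), Me3SiCl, THF/DMPU (4:1), −78 °C, then rt to 50 °C; 1 M HCl; then Me3SiCHN2, MeOH/toluene, 0 °C
Reagents that add atoms: (trimethylsilyl)diazomethane (C[Si](C)(C)C=[N+]=[N-])
Why: Ireland–Claisen rearrangement through a chair in which the carbinol methyl and ring D (cis to O–Si in the ketene acetal, the geometry favoured with DMPU) are equatorial, so the (S)-carbinol and the (E)-alkene should set quaternary C11 and C24 together and leave an (E)-propenyl group; the α′-blocked enone is deprotonated more slowly than the ester and any silyl dienol ether reverts on work-up.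

Step 8
Reactants: 21 methyl (2R,3R,4E)-3-{2-[(tert-butyldimethylsilyl)oxy]ethyl}-3-methyl-2-(2,5,5-trimethyl-6-oxocyclohex-1-en-1-yl)hex-4-enoate
Product: 22 methyl (2R,3R,4E)-3-(2-bromoethyl)-3-methyl-2-(2,5,5-trimethyl-6-oxocyclohex-1-en-1-yl)hex-4-enoate
Conditions: Ph3PBr2 (1.5 equiv), CH2Cl2, 0 °C to rt
Reagents that add atoms: dibromotriphenylphosphorane (BrP(Br)(c1ccccc1)(c1ccccc1)c1ccccc1)
Why: Direct conversion of a primary silyl ether into the bromide (oxyphosphonium formation, loss of silyl bromide, SN2 by bromide) without a separate deprotection.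

Step 9
Reactants: 22 methyl (2R,3R,4E)-3-(2-bromoethyl)-3-methyl-2-(2,5,5-trimethyl-6-oxocyclohex-1-en-1-yl)hex-4-enoate
Product: 23 methyl (1S,2R,4aR,8aS)-2,4a,7,7-tetramethyl-8-oxo-2-[(E)-prop-1-en-1-yl]decahydronaphthalene-1-carboxylate
Conditions: (Me3Si)3SiH (1.3 equiv) and AIBN (0.2 equiv) added over 8 h by syringe pump, toluene (0.01 M), 90 °C
Reagents that add atoms: none
Why: The silyl radical abstracts bromine to give the primary C14 radical, which adds to C15, the β-carbon of the ring D enone, and the resulting C23 α-keto radical takes hydrogen from the silane (radical chain; closest known type: Giese-type radical cyclization of haloalkyl enones). Ring C is closed 6-endo-trig, favoured over 5-exo attack at C23 because the nucleophilic alkyl radical pairs with the electrophilic β-carbon and gives the carbonyl-stabilized radical. C15 should be set by a chair transition state with the C24 ester equatorial, which places the incipient axial C16 methyl anti to the axial C12 methyl and avoids a 1,3-diaxial ester/methyl clash. C23 should be set by axial hydrogen delivery anti to the angular C16 methyl (trans fusion), and any cis isomer can still equilibrate in step 10. Direct reduction of the C14 radical is suppressed by slow addition of the slow donor (Me3Si)3SiH at high dilution, and the propenyl group is safe because attacking it would need a 4-exo closure.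

Step 10
Reactants: 23 methyl (1S,2R,4aR,8aS)-2,4a,7,7-tetramethyl-8-oxo-2-[(E)-prop-1-en-1-yl]decahydronaphthalene-1-carboxylate
Product: 25 (1S,2R,4aS,8aS)-2,4a,7,7-tetramethyl-2-[(E)-prop-1-en-1-yl]decahydronaphthalene-1-carboxylic acid, via hydrazone 24 (not isolated)
Conditions: N2H4·H2O, KOH, diethylene glycol, 130 °C then 200 °C (water distilled off), argon; HCl
Reagents that add atoms: potassium hydroxide ([K+].[OH-])
Why: Wolff–Kishner reduction (Huang-Minlon procedure, classical for γ-keto acids and esters) removes the temporary C22 carbonyl, while the hot alkali saponifies the ester and lets C23 equilibrate to the trans-fused arrangement before reduction.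

Step 11
Reactants: 25 (1S,2R,4aS,8aS)-2,4a,7,7-tetramethyl-2-[(E)-prop-1-en-1-yl]decahydronaphthalene-1-carboxylic acid
Product: 26 [(1S,2R,4aS,8aS)-2,4a,7,7-tetramethyl-2-[(E)-prop-1-en-1-yl]decahydronaphthalen-1-yl]methanol
Conditions: LiAlH4, THF, 0 °C to reflux; NaOH/H2O work-up
Reagents that add atoms: none
Why: Hydride reduction of the carboxylic acid to the primary alcohol (C25), with the isolated alkene inert.

Step 12
Reactants: 26 [(1S,2R,4aS,8aS)-2,4a,7,7-tetramethyl-2-[(E)-prop-1-en-1-yl]decahydronaphthalen-1-yl]methanol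
Product: 27 (1S,2R,4aS,8aS)-1-(iodomethyl)-2,4a,7,7-tetramethyl-2-[(E)-prop-1-en-1-yl]decahydronaphthalene
Conditions: I2, PPh3, imidazole, CH2Cl2, 0 °C to rt
Reagents that add atoms: iodine ([I][I])
Why: Appel-type iodination (alkoxyphosphonium, then SN2 by iodide) at the primary carbon.

Step 13
Reactants: 27 (1S,2R,4aS,8aS)-1-(iodomethyl)-2,4a,7,7-tetramethyl-2-[(E)-prop-1-en-1-yl]decahydronaphthalene; 28 acetone N,N-dimethylhydrazone
Product: 31 4-[(1S,2R,4aS,8aS)-2,4a,7,7-tetramethyl-2-[(E)-prop-1-en-1-yl]decahydronaphthalen-1-yl]butan-2-one, via lithiated hydrazone 29 (not isolated), via alkylated hydrazone 30 (not isolated)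
Conditions: 28, LiN(iPr)2, THF, 0 °C; then 27, THF/DMPU, −78 °C to rt; then aq. oxalic acid, Et2O, rt
Reagents that add atoms: water (O)
Why: Corey–Enders azaenolate alkylation, in which the strongly nucleophilic but weakly basic metalated hydrazone displaces the β-branched primary iodide by SN2 and mild hydrolysis frees the methyl ketone (C26, C2, C1).

Step 14
Reactants: 31 4-[(1S,2R,4aS,8aS)-2,4a,7,7-tetramethyl-2-[(E)-prop-1-en-1-yl]decahydronaphthalen-1-yl]butan-2-one
Product: 33 (1S,2S,4aS,8aS)-2,4a,7,7-tetramethyl-1-(3-oxobutyl)decahydronaphthalene-2-carbaldehyde, via ozonide 32 (not isolated)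
Conditions: O3, CH2Cl2, −78 °C; then PPh3, −78 °C to rt
Reagents that add atoms: ozone ([O-][O+]=O)
Why: Ozonolysis of the only C=C bond with reductive work-up gives the non-enolisable α-quaternary aldehyde C9.

Step 15
Reactants: 33 (1S,2S,4aS,8aS)-2,4a,7,7-tetramethyl-1-(3-oxobutyl)decahydronaphthalene-2-carbaldehyde; 34 cyclopent-2-en-1-one
Product: 36 (2S,3S)-2-[(R)-hydroxy{(1S,2S,4aS,8aS)-2,4a,7,7-tetramethyl-1-(3-oxobutyl)decahydronaphthalen-2-yl}methyl]-3-methylcyclopentan-1-one, via zinc enolate 35 (not isolated)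
Conditions: 34, Me2Zn (1.2 equiv), Cu(OTf)2 (2 mol %), chiral phosphoramidite ligand (4 mol %), toluene, −30 °C; then 33, −30 °C to −10 °C; aq. NH4Cl
Reagents that add atoms: dimethylzinc (C[Zn]C)
Why: Copper-catalysed asymmetric conjugate addition sets C6 and gives the regiodefined zinc enolate, which should add to the aldehyde (faster than to the methyl ketone) trans to the new methyl through a Zimmerman–Traxler anti transition state; C8 is rewritten in steps 19–20, so only C6 matters here.

Step 16
Reactants: 36 (2S,3S)-2-[(R)-hydroxy{(1S,2S,4aS,8aS)-2,4a,7,7-tetramethyl-1-(3-oxobutyl)decahydronaphthalen-2-yl}methyl]-3-methylcyclopentan-1-one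
Product: 37 triethylsilyl ether of 36
Conditions: Et3SiOTf, 2,6-lutidine, CH2Cl2, −78 °C
Reagents that add atoms: triethylsilyl trifluoromethanesulfonate (CC[Si](CC)(CC)OS(=O)(=O)C(F)(F)F)
Why: Silylation of the hindered aldol hydroxyl blocks retro-aldol cleavage and titanium alkoxide formation in the next step.

Step 17
Reactants: 37 triethylsilyl ether of 36
Product: 38 tetracyclic silyl ether (O-triethylsilyl derivative of the C8 epimer of 42)
Conditions: TiCl3(DME)1.5, Zn(Cu), DME, reflux; 37 added over 30 h (final 0.002 M)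
Reagents that add atoms: none
Why: Intramolecular McMurry coupling of the cyclopentanone (C3) with the methyl ketone (C2) under high dilution closes ring B and forms the tetrasubstituted C2=C3 bond, whose geometry (C26 cis to C8) is dictated by the eight-membered ring.

Step 18
Reactants: 38 tetracyclic silyl ether
Product: 39 C8 epimer of 42 (H8 trans to the C9 hydroxyl)
Conditions: Bu4NF, THF, rt to 50 °C
Reagents that add atoms: none
Why: Fluoride cleavage of the silyl ether frees the C9 hydroxyl for elimination.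

Step 19
Reactants: 39 C8 epimer of 42
Product: 40 tetracyclic diene (C8=C9 and C2=C3 in ring B)
Conditions: Ph2S[OC(CF3)2Ph]2 (Martin sulfurane), benzene, rt
Reagents that add atoms: none
Why: Martin sulfurane dehydration by anti elimination (H8 and the C9 oxygen are trans in 39) can only form the C8=C9 alkene because C11 is quaternary, which erases the wrong C8 configuration.

Step 20
Reactants: 40 tetracyclic diene
Product: 42 target alcohol CNP0399382.1 (6S,8S,9R,11S,15S,23S,24S in the numbering above), via alkylborane 41 (not isolated)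
Conditions: BH3·THF (1.1 equiv), THF, 0 °C; then NaOH, H2O2, 0 °C to rt
Reagents that add atoms: hydrogen peroxide (OO)
Why: Hydroboration–oxidation places boron on C9, the less substituted end of the trisubstituted (not the tetrasubstituted) alkene, and syn addition from the face opposite the axial C12 methyl on C11 and the C7 methyl on C6 (as in hydroboration of Δ5-steroids anti to the angular methyl) should set H8 and the C9 hydroxyl cis as in the target.

**Compound list**

1 | tert-butyl(but-3-yn-1-yloxy)dimethylsilane | C#CCCO[Si](C)(C)C(C)(C)C | starting material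
2 | (E)-[4-(tert-butyldimethylsilyloxy)-2-methylbut-1-en-1-yl]dimethylalane | C[Al](C)/C=C(\C)CCO[Si](C)(C)C(C)(C)C | intermediate (not isolated)
3 | (E)-tert-butyl[(4-iodo-3-methylbut-3-en-1-yl)oxy]dimethylsilane | I/C=C(\C)CCO[Si](C)(C)C(C)(C)C | intermediate
4 | N-methoxy-N-methylacetamide | CC(=O)N(C)OC | starting material
5 | (E)-[4-(tert-butyldimethylsilyloxy)-2-methylbut-1-en-1-yl]lithium | [Li]/C=C(\C)CCO[Si](C)(C)C(C)(C)C | intermediate (not isolated)
6 | (E)-6-[(tert-butyldimethylsilyl)oxy]-4-methylhex-3-en-2-one | CC(=O)/C=C(\C)CCO[Si](C)(C)C(C)(C)C | intermediate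
7 | (2S,3E)-6-[(tert-butyldimethylsilyl)oxy]-4-methylhex-3-en-2-ol | C[C@H](O)/C=C(\C)CCO[Si](C)(C)C(C)(C)C | intermediate
8 | bromoacetyl bromide | BrCC(=O)Br | starting material
9 | (2S,3E)-6-[(tert-butyldimethylsilyl)oxy]-4-methylhex-3-en-2-yl bromoacetate | C[C@H](OC(=O)CBr)/C=C(\C)CCO[Si](C)(C)C(C)(C)C | intermediate
10 | 3-methylcyclohex-2-en-1-one | CC1=CC(=O)CCC1 | starting material
11 | lithium 5-methylcyclohexa-1,5-dien-1-olate | [Li+].[O-]C1=CCCC(C)=C1 | intermediate (not isolated)
12 | 3,6-dimethylcyclohex-2-en-1-one (racemic) | CC1=CC(=O)C(C)CC1 | intermediate (not isolated)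
13 | lithium 2,5-dimethylcyclohexa-1,5-dien-1-olate | [Li+].[O-]C1=C(C)CCC(C)=C1 | intermediate (not isolated)
14 | 3,6,6-trimethylcyclohex-2-en-1-one | CC1=CC(=O)C(C)(C)CC1 | intermediate
15 | potassium 3,6,6-trimethylcyclohexa-1,3-dien-1-olate | [K+].[O-]C1=CC(C)=CCC1(C)C | intermediate (not isolated)
16 | (2S,3E)-6-[(tert-butyldimethylsilyl)oxy]-4-methylhex-3-en-2-yl (2,5,5-trimethyl-6-oxocyclohex-2-en-1-yl)acetate (both epimers at the ring carbon) | C[C@H](OC(=O)CC1C(C)=CCC(C)(C)C1=O)/C=C(\C)CCO[Si](C)(C)C(C)(C)C | intermediate (not isolated)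
17 | (2S,3E)-6-[(tert-butyldimethylsilyl)oxy]-4-methylhex-3-en-2-yl (2,5,5-trimethyl-6-oxocyclohex-1-en-1-yl)acetate | C[C@H](OC(=O)CC1=C(C)CCC(C)(C)C1=O)/C=C(\C)CCO[Si](C)(C)C(C)(C)C | intermediate
18 | trimethylsilyl ketene acetal of 17 (ring D cis to OSiMe3) | C[C@H](O/C(O[Si](C)(C)C)=C/C1=C(C)CCC(C)(C)C1=O)/C=C(\C)CCO[Si](C)(C)C(C)(C)C | intermediate (not isolated)
19 | trimethylsilyl (2R,3R,4E)-3-{2-[(tert-butyldimethylsilyl)oxy]ethyl}-3-methyl-2-(2,5,5-trimethyl-6-oxocyclohex-1-en-1-yl)hex-4-enoate | C/C=C/[C@@](C)(CCO[Si](C)(C)C(C)(C)C)[C@@H](C(=O)O[Si](C)(C)C)C1=C(C)CCC(C)(C)C1=O | intermediate (not isolated)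
20 | (2R,3R,4E)-3-{2-[(tert-butyldimethylsilyl)oxy]ethyl}-3-methyl-2-(2,5,5-trimethyl-6-oxocyclohex-1-en-1-yl)hex-4-enoic acid | C/C=C/[C@@](C)(CCO[Si](C)(C)C(C)(C)C)[C@@H](C(=O)O)C1=C(C)CCC(C)(C)C1=O | intermediate (not isolated)
21 | methyl (2R,3R,4E)-3-{2-[(tert-butyldimethylsilyl)oxy]ethyl}-3-methyl-2-(2,5,5-trimethyl-6-oxocyclohex-1-en-1-yl)hex-4-enoate | C/C=C/[C@@](C)(CCO[Si](C)(C)C(C)(C)C)[C@@H](C(=O)OC)C1=C(C)CCC(C)(C)C1=O | intermediate
22 | methyl (2R,3R,4E)-3-(2-bromoethyl)-3-methyl-2-(2,5,5-trimethyl-6-oxocyclohex-1-en-1-yl)hex-4-enoate | C/C=C/[C@@](C)(CCBr)[C@@H](C(=O)OC)C1=C(C)CCC(C)(C)C1=O | intermediate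
23 | methyl (1S,2R,4aR,8aS)-2,4a,7,7-tetramethyl-8-oxo-2-[(E)-prop-1-en-1-yl]decahydronaphthalene-1-carboxylate | C/C=C/[C@@]1(C)CC[C@]2(C)CCC(C)(C)C(=O)[C@H]2[C@@H]1C(=O)OC | intermediate
24 | hydrazone of the keto acid derived from 23 | C/C=C/[C@@]1(C)CC[C@]2(C)CCC(C)(C)C(=NN)[C@H]2[C@@H]1C(=O)O | intermediate (not isolated)
25 | (1S,2R,4aS,8aS)-2,4a,7,7-tetramethyl-2-[(E)-prop-1-en-1-yl]decahydronaphthalene-1-carboxylic acid | C/C=C/[C@@]1(C)CC[C@]2(C)CCC(C)(C)C[C@H]2[C@@H]1C(=O)O | intermediate
26 | [(1S,2R,4aS,8aS)-2,4a,7,7-tetramethyl-2-[(E)-prop-1-en-1-yl]decahydronaphthalen-1-yl]methanol | C/C=C/[C@@]1(C)CC[C@]2(C)CCC(C)(C)C[C@H]2[C@@H]1CO | intermediate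
27 | (1S,2R,4aS,8aS)-1-(iodomethyl)-2,4a,7,7-tetramethyl-2-[(E)-prop-1-en-1-yl]decahydronaphthalene | C/C=C/[C@@]1(C)CC[C@]2(C)CCC(C)(C)C[C@H]2[C@@H]1CI | intermediate
28 | acetone N,N-dimethylhydrazone | CC(C)=NN(C)C | starting material
29 | lithiated acetone N,N-dimethylhydrazone | [Li]CC(C)=NN(C)C | intermediate (not isolated)
30 | N,N-dimethylhydrazone of 31 | C/C=C/[C@@]1(C)CC[C@]2(C)CCC(C)(C)C[C@H]2[C@@H]1CCC(C)=NN(C)C | intermediate (not isolated)
31 | 4-[(1S,2R,4aS,8aS)-2,4a,7,7-tetramethyl-2-[(E)-prop-1-en-1-yl]decahydronaphthalen-1-yl]butan-2-one | C/C=C/[C@@]1(C)CC[C@]2(C)CCC(C)(C)C[C@H]2[C@@H]1CCC(C)=O | intermediate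
32 | ozonide (1,2,4-trioxolane) of 31 | CC1OC(OO1)[C@@]2(C)CC[C@]3(C)CCC(C)(C)C[C@H]3[C@@H]2CCC(C)=O | intermediate (not isolated)
33 | (1S,2S,4aS,8aS)-2,4a,7,7-tetramethyl-1-(3-oxobutyl)decahydronaphthalene-2-carbaldehyde | O=C[C@@]1(C)CC[C@]2(C)CCC(C)(C)C[C@H]2[C@@H]1CCC(C)=O | intermediate
34 | cyclopent-2-en-1-one | O=C1C=CCC1 | starting material
35 | methylzinc (S)-3-methylcyclopent-1-en-1-olate | C[Zn]OC1=C[C@@H](C)CC1 | intermediate (not isolated)
36 | (2S,3S)-2-[(R)-hydroxy{(1S,2S,4aS,8aS)-2,4a,7,7-tetramethyl-1-(3-oxobutyl)decahydronaphthalen-2-yl}methyl]-3-methylcyclopentan-1-one | O=C1CC[C@H](C)[C@H]1[C@@H](O)[C@@]2(C)CC[C@]3(C)CCC(C)(C)C[C@H]3[C@@H]2CCC(C)=O | intermediate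
37 | triethylsilyl ether of 36 | O=C1CC[C@H](C)[C@H]1[C@@H](O[Si](CC)(CC)CC)[C@@]2(C)CC[C@]3(C)CCC(C)(C)C[C@H]3[C@@H]2CCC(C)=O | intermediate
38 | tetracyclic silyl ether (O-triethylsilyl derivative of the C8 epimer of 42) | C/C1=C2\CC[C@H](C)[C@H]2[C@@H](O[Si](CC)(CC)CC)[C@@]2(C)CC[C@]3(C)CCC(C)(C)C[C@H]3[C@@H]2CC1 | intermediate
39 | C8 epimer of 42 | C/C1=C2\CC[C@H](C)[C@H]2[C@@H](O)[C@@]2(C)CC[C@]3(C)CCC(C)(C)C[C@H]3[C@@H]2CC1 | intermediate
40 | tetracyclic diene (C8=C9, C2=C3) | C/C1=C2\CC[C@H](C)/C2=C/[C@@]2(C)CC[C@]3(C)CCC(C)(C)C[C@H]3[C@@H]2CC1 | intermediate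
41 | C9 alkylborane from 40 | C/C1=C2\CC[C@H](C)[C@@H]2[C@@H](B)[C@@]2(C)CC[C@]3(C)CCC(C)(C)C[C@H]3[C@@H]2CC1 | intermediate (not isolated)
42 | CNP0399382.1 (target alcohol) | C/C1=C2\CC[C@H](C)[C@@H]2[C@@H](O)[C@@]2(C)CC[C@]3(C)CCC(C)(C)C[C@H]3[C@@H]2CC1 | target

**Summary**

Total: 20 steps. Longest linear sequence: 19 steps (1–4 and 6–20); step 5 is the only side branch.

Three steps most likely to fail:

Step 17 (McMurry closure of ring B). The slow closure of an eight-membered ring with a tetrasubstituted alkene may be outrun by intermolecular coupling, may stop at the titanium pinacolate, or may be preceded by β-elimination of the C9 silyloxy group. The fallback sets out from 37 and comes back at 38, replacing the one-pot titanium reaction by a stepwise reductive coupling and a stereospecific deoxygenation. SmI2 in THF/HMPA at rt should effect ketone–ketone pinacol cyclization to the silyl-protected tetracyclic cis-2,3-diol F1. 1,1′-Thiocarbonyldiimidazole in toluene at 110 °C should convert it into the cyclic thionocarbonate F2. Corey–Winter fragmentation with 1,3-dimethyl-2-phenyl-1,3,2-diazaphospholidine at 40 °C, a syn elimination that can only give the ring-cis alkene, should then deliver 38.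

Step 7 (Ireland–Claisen rearrangement). Competing γ-deprotonation of the enone, or poor control of ketene acetal geometry in this congested ester, may lower conversion or erode the C24 configuration that the key step relies on. The fallback sets out from 17 and comes back at 21, and removes the competing acidic site before enolization. Luche reduction (NaBH4, CeCl3·7H2O, MeOH, −20 °C) should give the ring D allylic alcohol F3. Ireland–Claisen rearrangement with LiN(iPr)2 (2.3 equiv) and Me3SiCl (the hydroxyl is silylated in the flask and freed on acidic work-up), followed by Me3SiCHN2, should give the hydroxy ester F4. Dess–Martin oxidation should then return the enone 21.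

Step 20 (hydroboration–oxidation). Facial selectivity on the flexible eight-membered diene may be insufficient, or the tetrasubstituted alkene may also react. The fallback sets out from 37 and comes back at 42; it keeps the aldol-derived C9 oxygen and sets C8 by kinetic protonation before ring closure, so that neither elimination nor hydroboration is needed. Me3SiOTf and Et3N (CH2Cl2, 0 °C) should give the bis(trimethylsilyl enol ether) F5, with the ring ketone enolized toward the more substituted C8. MeLi (THF, −78 °C) followed by protonation with 2,6-di-tert-butyl-4-methylphenol from the face anti to the C7 methyl should give the cis-2,3-disubstituted cyclopentanone F6, in which C8 and C9 both match the target. McMurry coupling as in step 17 should give the triethylsilyl ether of the target F7, and Bu4NF should release 42. This is kept as a fallback because the cis ketone may epimerize during the titanium step.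

Further compounds
F1 | step 17 | silyl-protected tetracyclic cis-2,3-diol (pinacol of 37) | CC1(O)C2(O)CC[C@H](C)[C@H]2[C@@H](O[Si](CC)(CC)CC)[C@@]2(C)CC[C@]3(C)CCC(C)(C)C[C@H]3[C@@H]2CC1
F2 | step 17 | cyclic thionocarbonate of F1 | CC12OC(=S)OC23CC[C@H](C)[C@H]3[C@@H](O[Si](CC)(CC)CC)[C@@]3(C)CC[C@]4(C)CCC(C)(C)C[C@H]4[C@@H]3CC1
F3 | step 7 | (2S,3E)-6-[(tert-butyldimethylsilyl)oxy]-4-methylhex-3-en-2-yl (6-hydroxy-2,5,5-trimethylcyclohex-1-en-1-yl)acetate | C[C@H](OC(=O)CC1=C(C)CCC(C)(C)C1O)/C=C(\C)CCO[Si](C)(C)C(C)(C)C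
F4 | step 7 | methyl (2R,3R,4E)-3-{2-[(tert-butyldimethylsilyl)oxy]ethyl}-2-(6-hydroxy-2,5,5-trimethylcyclohex-1-en-1-yl)-3-methylhex-4-enoate | C/C=C/[C@@](C)(CCO[Si](C)(C)C(C)(C)C)[C@@H](C(=O)OC)C1=C(C)CCC(C)(C)C1O
F5 | step 20 | bis(trimethylsilyl enol ether) of 37 | C[Si](C)(C)OC1=C([C@@H](O[Si](CC)(CC)CC)[C@@]2(C)CC[C@]3(C)CCC(C)(C)C[C@H]3[C@@H]2CC=C(C)O[Si](C)(C)C)[C@@H](C)CC1
F6 | step 20 | C8 epimer of 37 (cis-2,3-disubstituted cyclopentanone) | O=C1CC[C@H](C)[C@@H]1[C@@H](O[Si](CC)(CC)CC)[C@@]2(C)CC[C@]3(C)CCC(C)(C)C[C@H]3[C@@H]2CCC(C)=O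
F7 | step 20 | triethylsilyl ether of 42 | C/C1=C2\CC[C@H](C)[C@@H]2[C@@H](O[Si](CC)(CC)CC)[C@@]2(C)CC[C@]3(C)CCC(C)(C)C[C@H]3[C@@H]2CC1
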